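**Retrosynthetic overview**
1. The last bond cut is C8–CH2 between the chromene ring and C3 of the pyranone: acylchromene 11, pyranone 16 and a one-carbon iminium salt are joined by a Mannich/methide coupling (step 7).
2. The isobutyryl group at C6 comes from directed lithiation of chromene 7 between its two OMOM groups (step 3).
3. The 2H-pyran ring is opened at O1–C2 and at C3=C4, leading back to salicylaldehyde 2 and 2-methylprop-1-enylboronic acid 3. The enabling feature is that C4 sits on C4a, ortho to the oxygen-bearing C8a, so the pyran ring is the closed valence isomer of the 1-oxatriene O1=C8a–C4a=C4–C3=C2 (an ortho-quinone methide), with C4 a masked formyl carbon and C2 a stereochemistry-free gem-dimethyl terminus.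
4. Ring order: the benzene ring is bought (2,4,6-trihydroxybenzaldehyde); the pyran ring of the chromene is closed in step 2; the 2-pyranone ring is made separately from an open-chain tricarbonyl ester (step 6); the ring systems are united in step 7.

Key step: step 2

Remark on the chemistry: the target has no stereocentre. Racemic centres appear only in transient adduct 5 and in the enolisable ester 15, and both are erased. Compounds 1, 3, 8, 12 and 13 are taken as commercially available.

**Step 1**
Reactants: 1 2,4,6-trihydroxybenzaldehyde
Product: 2 2-hydroxy-4,6-bis(methoxymethoxy)benzaldehyde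
Conditions: MOMCl (2.2 equiv), i-Pr2NEt, CH2Cl2, 0 °C to rt
Reagents that add atoms: chloromethyl methyl ether (MOMCl), COCCl
Why: Williamson-type O-alkylation (MOM ether formation) should take the para hydroxyl and one ortho hydroxyl, while the last ortho hydroxyl, held in a hydrogen bond to the formyl oxygen, stays free under amine-base conditions; no stereocentre is formed.

**Step 2**
Reactants: 2 2-hydroxy-4,6-bis(methoxymethoxy)benzaldehyde, 3 2-methylprop-1-en-1-ylboronic acid
Product: 7 5,7-bis(methoxymethoxy)-2,2-dimethyl-2H-chromene, via iminium phenolate 4 (not isolated), via Petasis amine adduct 5 (not isolated), via ortho-quinone methide 6 (not isolated)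
Conditions: 3 (1.5 equiv), Bn2NH (40 mol %), 1,4-dioxane, 90 °C
Reagents that add atoms: none
Why: Bn2NH condenses with the formyl group of 2 to iminium phenolate 4, the free ortho oxygen binds the boron of 3, and the resulting boronate passes its alkenyl group intramolecularly to the iminium carbon (Petasis borono-Mannich reaction, forming C4–C3) to give 5, which then expels Bn2NH for re-entry into the cycle and gives ortho-quinone methide 6. The 1-oxatriene of 6 closes by a thermal disrotatory 6π oxa-electrocyclisation that forms O1–C2 and the six-membered 2H-pyran ring, driven by rearomatisation of the benzene ring, so that the C4–C3 bond emerges as the C3=C4 double bond. The closest known reaction type is the amine-catalysed condensation of salicylaldehydes with alkenylboronic acids to 2H-chromenes. No stereocentre remains, because the racemic benzylic centre of 5 is erased on amine loss and C2 carries two methyl groups. The step needs regioselectivity in the choice of ring oxygen, and the substrate secures it: only the oxygen at C2 of 2 is a free hydroxyl (the other ortho oxygen and the para oxygen are MOM ethers), and this same hydroxyl is the only site that can deliver boron, so no other position should react.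

**Step 3**
Reactants: 7 5,7-bis(methoxymethoxy)-2,2-dimethyl-2H-chromene, 8 N-methoxy-N,2-dimethylpropanamide
Product: 10 1-[5,7-bis(methoxymethoxy)-2,2-dimethyl-2H-chromen-6-yl]-2-methylpropan-1-one, via aryllithium 9 (not isolated)
Conditions: n-BuLi, THF, 0 °C; then 8, −78 °C to rt; NH4Cl (aq)
Reagents that add atoms: none
Why: Directed ortho-metalation followed by a Weinreb ketone synthesis: C6–H lies between two OMOM groups that both coordinate lithium and should be removed in preference to C8–H (one OMOM group and the hindered ring oxygen), and the N-methoxy-N-methyl amide should deliver the acyl group once without over-addition.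

**Step 4**
Reactants: 10 1-[5,7-bis(methoxymethoxy)-2,2-dimethyl-2H-chromen-6-yl]-2-methylpropan-1-one
Product: 11 1-(5,7-dihydroxy-2,2-dimethyl-2H-chromen-6-yl)-2-methylpropan-1-one
Conditions: 3 M HCl (aq), MeOH, 50 °C
Reagents that add atoms: none
Why: Acid-catalysed acetal cleavage of both MOM ethers (transacetalisation to methanol), assisted by the ortho ketone, under dilute conditions of the kind that acyl-substituted 2,2-dimethyl-2H-chromenes tolerate.

**Step 5**
Reactants: 12 methyl 3-oxopentanoate, 13 N-methoxy-N-methylpropanamide
Product: 15 methyl 4-methyl-3,5-dioxoheptanoate, via ester dianion 14 (not isolated)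
Conditions: NaH, THF, 0 °C; n-BuLi, 0 °C; then 13, 0 °C to rt; 1 M HCl (aq)
Reagents that add atoms: none
Why: Huckin–Weiler dianion chemistry: the more reactive γ-carbanion of the β-keto ester dianion should be C-acylated by the Weinreb amide, giving the 3,5-dioxo ester as a racemic, largely enolised compound whose stereocentre disappears in step 6.

**Step 6**
Reactants: 15 methyl 4-methyl-3,5-dioxoheptanoate
Product: 16 6-ethyl-4-hydroxy-5-methyl-2H-pyran-2-one
Conditions: DBU, toluene, reflux; then 1 M HCl (aq)
Reagents that add atoms: none
Why: Base-mediated lactonisation (intramolecular O-acylation of the C5 enolate oxygen by the methyl ester, a 6-exo-trig addition–elimination) should give the stabilised 4-hydroxy-2-pyranone.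

**Step 7**
Reactants: 11 1-(5,7-dihydroxy-2,2-dimethyl-2H-chromen-6-yl)-2-methylpropan-1-one, 16 6-ethyl-4-hydroxy-5-methyl-2H-pyran-2-one
Product: 19 3-{[5,7-dihydroxy-2,2-dimethyl-6-(2-methylpropanoyl)-2H-chromen-8-yl]methyl}-6-ethyl-4-hydroxy-5-methyl-2H-pyran-2-one (target), via pyranone Mannich base 17 (not isolated), via pyranone methide 18 (not isolated)
Conditions: 16, CH2=NMe2+ I− (1.0 equiv), MeCN, rt; then 11, 60 °C
Reagents that add atoms: Eschenmoser's salt (N,N-dimethylmethyleneiminium iodide), C=[N+](C)C.[I-]
Why: Mannich aminomethylation at the only free enolic carbon (C3) of 16, loss of dimethylamine to methide 18, and Friedel–Crafts-type conjugate addition of phenol 11 through C8, its single unsubstituted ring carbon, as in the known methylene bridging of acylphloroglucinols with 4-hydroxy-2-pyranones; no stereocentre is formed.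

**Compound list**
1 | 2,4,6-trihydroxybenzaldehyde | O=Cc1c(O)cc(O)cc1O | starting material
2 | 2-hydroxy-4,6-bis(methoxymethoxy)benzaldehyde | COCOc1cc(O)c(C=O)c(OCOC)c1 | intermediate
3 | 2-methylprop-1-en-1-ylboronic acid | CC(C)=CB(O)O | starting material
4 | N,N-dibenzyl-1-[2-oxido-4,6-bis(methoxymethoxy)phenyl]methaniminium (iminium phenolate zwitterion) | COCOc1cc([O-])c(C=[N+](Cc2ccccc2)Cc2ccccc2)c(OCOC)c1 | intermediate
5 | 2-[1-(dibenzylamino)-3-methylbut-2-en-1-yl]-3,5-bis(methoxymethoxy)phenol (racemic) | COCOc1cc(O)c(C(C=C(C)C)N(Cc2ccccc2)Cc2ccccc2)c(OCOC)c1 | intermediate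
6 | (6Z)-3,5-bis(methoxymethoxy)-6-(3-methylbut-2-en-1-ylidene)cyclohexa-2,4-dien-1-one | CC(C)=C/C=C1\C(=O)C=C(OCOC)C=C1OCOC | intermediate
7 | 5,7-bis(methoxymethoxy)-2,2-dimethyl-2H-chromene | COCOc1cc(OCOC)c2C=CC(C)(C)Oc2c1 | intermediate
8 | N-methoxy-N,2-dimethylpropanamide | CC(C)C(=O)N(C)OC | starting material
9 | [5,7-bis(methoxymethoxy)-2,2-dimethyl-2H-chromen-6-yl]lithium | [Li]c1c(OCOC)cc2OC(C)(C)C=Cc2c1OCOC | intermediate
10 | 1-[5,7-bis(methoxymethoxy)-2,2-dimethyl-2H-chromen-6-yl]-2-methylpropan-1-one | CC(C)C(=O)c1c(OCOC)cc2OC(C)(C)C=Cc2c1OCOC | intermediate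
11 | 1-(5,7-dihydroxy-2,2-dimethyl-2H-chromen-6-yl)-2-methylpropan-1-one | CC(C)C(=O)c1c(O)cc2OC(C)(C)C=Cc2c1O | intermediate
12 | methyl 3-oxopentanoate | CCC(=O)CC(=O)OC | starting material
13 | N-methoxy-N-methylpropanamide | CCC(=O)N(C)OC | starting material
14 | lithium sodium dianion of methyl 3-oxopentanoate | C[CH-]C(=O)[CH-]C(=O)OC.[Li+].[Na+] | intermediate
15 | methyl 4-methyl-3,5-dioxoheptanoate (racemic, enolisable) | CCC(=O)C(C)C(=O)CC(=O)OC | intermediate
16 | 6-ethyl-4-hydroxy-5-methyl-2H-pyran-2-one | CCc1oc(=O)cc(O)c1C | intermediate
17 | 3-[(dimethylamino)methyl]-6-ethyl-4-hydroxy-5-methyl-2H-pyran-2-one (formed as its hydroiodide) | CCc1oc(=O)c(CN(C)C)c(O)c1C | intermediate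
18 | 6-ethyl-5-methyl-3-methylidene-2H-pyran-2,4(3H)-dione | CCC1=C(C)C(=O)C(=C)C(=O)O1 | intermediate
19 | 3-{[5,7-dihydroxy-2,2-dimethyl-6-(2-methylpropanoyl)-2H-chromen-8-yl]methyl}-6-ethyl-4-hydroxy-5-methyl-2H-pyran-2-one | CCc1oc(=O)c(Cc2c(O)c(C(=O)C(C)C)c(O)c3c2OC(C)(C)C=C3)c(O)c1C | target

**Step count**
Total steps: 7. Longest linear sequence: 5 (steps 1, 2, 3, 4, 7); steps 5 and 6 form the convergent pyranone branch.

**Steps most likely to fail**

Step 2. Condensation and alkenyl transfer at the hindered, electron-rich formyl group (flanked by two oxygens) may be slow, so that protodeboronation of 3 outruns the coupling. The fallback makes the same two bonds in two operations. Setting out from 2, addition of excess 2-methylprop-1-en-1-ylmagnesium bromide (Me2C=CHMgBr, THF, 0 °C) should give the allylic benzylic alcohol 2-(1-hydroxy-3-methylbut-2-en-1-yl)-3,5-bis(methoxymethoxy)phenol F1. Gentle dehydration of F1 (silica gel or MgSO4, toluene, 80 °C) should then generate ortho-quinone methide 6, which closes by the same oxa-6π electrocyclisation, and the route is rejoined at 7.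

Step 3. Proton transfer from the branched amide to the doubly ortho-substituted aryllithium, or slow acyl transfer, may return 7. The fallback changes the electrophile and adds a redox step. Setting out from 7, lithiation as before to 9 and trapping with the small, fast electrophile 2-methylpropanal should give 1-[5,7-bis(methoxymethoxy)-2,2-dimethyl-2H-chromen-6-yl]-2-methylpropan-1-ol F2. Oxidation of F2 with Dess–Martin periodinane (CH2Cl2, NaHCO3, rt) should then give the ketone, and the route is rejoined at 10.

Step 7. Methide 18 may be consumed by unreacted pyranone (methylene-bis-pyranone formation) faster than the hindered C8 of 11 is alkylated. The fallback reverses the roles of the partners. Setting out from 11, aminomethylation at C8 with CH2=NMe2+ I− (MeCN, rt, then NaHCO3) should give 1-{8-[(dimethylamino)methyl]-5,7-dihydroxy-2,2-dimethyl-2H-chromen-6-yl}-2-methylpropan-1-one F3. Heating F3 with 16 (1,4-dioxane, 90 °C) should expel dimethylamine to the arene-based ortho-quinone methide, which is trapped by C3 of the pyranone, and the route is rejoined at 19.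

**Further compounds**
F1 | step 2 | 2-(1-hydroxy-3-methylbut-2-en-1-yl)-3,5-bis(methoxymethoxy)phenol | COCOc1cc(O)c(C(O)C=C(C)C)c(OCOC)c1
F2 | step 3 | 1-[5,7-bis(methoxymethoxy)-2,2-dimethyl-2H-chromen-6-yl]-2-methylpropan-1-ol | CC(C)C(O)c1c(OCOC)cc2OC(C)(C)C=Cc2c1OCOC
F3 | step 7 | 1-{8-[(dimethylamino)methyl]-5,7-dihydroxy-2,2-dimethyl-2H-chromen-6-yl}-2-methylpropan-1-one | CC(C)C(=O)c1c(O)c(CN(C)C)c2OC(C)(C)C=Cc2c1O
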